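**Plan**
- The free 5-OH of unit A is masked as a pivalate, then the C4–C4a bond of unit A (the 5-hydroxyflavan) is cut. C4a lies between the O1-bearing C8a and the oxygenated C5, and C4 carries the ether oxygen, so an aryl bromide at C4a and a secondary α-alkoxy trifluoroborate at C4, tethered through O1–C2–C3, can close the pyran ring by a stereoretentive sp3–sp2 Suzuki coupling.
- Further cuts: O1–C2 (Mitsunobu aryl ether), the C4–O bond of the inter-flavan ether (alkoxide 1,2-shift on an α-chloro boronic ester), C3–C4 (Matteson homologation), C3–B (borylation of a chlorohydrin); unit B is cut at C2'–phenyl (aryl addition to a chromone).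
- Forward: the unit-B pyran ring is made first (acetophenone, chromone, flavanone, trans-flavan-4-ol). In parallel the C2–C3–C4 chain is grown on boron from (S)-2-chloro-1-phenylethanol. The unit-B alkoxide is then placed on C4, the bromophenol on C2, and the unit-A pyran ring closes last.
- Stereochemistry: C2' from a Pd/PyOX-catalysed asymmetric aryl addition; C4' from cis-selective hydride reduction followed by Mitsunobu inversion; C2 from the chloro alcohol with one Mitsunobu inversion; C4 from the (S,S)-DICHED-directed homologation (1R chloride), inverted by the alkoxide shift and carried into the ring with retention.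

Key step: step 18

Assumption: the (S,S)-diol is taken to give the (1R)-chloride (Matteson's rule, R,R-diol gives αS) and (R)-t-BuPyOX the 2S flavanone (the S ligand gives R adducts of cyclic enones); if either sense were opposite, the antipodal diol or ligand would be used.

**Route**

Step 1
Reactants: 1 3,4,5-trimethoxyphenol
Product: 2 1-(6-hydroxy-2,3,4-trimethoxyphenyl)ethan-1-one
Conditions: AcOH, BF3·OEt2, 90 °C
Reagents that add atoms: acetic acid, CC(=O)O
Why: BF3-mediated Friedel–Crafts C-acylation ortho to the phenol should give a single ketone because the two ortho positions of 1 are equivalent.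

Step 2
Reactants: 2 1-(6-hydroxy-2,3,4-trimethoxyphenyl)ethan-1-one
Product: 4 5,6,7-trimethoxy-4H-chromen-4-one, via enaminone 3 (not isolated)
Conditions: Me2NCH(OMe)2, toluene, 100 °C; then conc. HCl, CH2Cl2, 40 °C
Reagents that add atoms: N,N-dimethylformamide dimethyl acetal, COC(OC)N(C)C
Why: Enaminone formation at the methyl ketone followed by acid-induced addition–elimination of the phenol is the standard enaminone chromone annulation.

Step 3
Reactants: 4 5,6,7-trimethoxy-4H-chromen-4-one; 5 phenylboronic acid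
Product: 6 (S)-5,6,7-trimethoxy-2-phenylchroman-4-one
Conditions: Pd(OCOCF3)2 (5 mol %), (R)-t-BuPyOX (6 mol %), NH4PF6, H2O, ClCH2CH2Cl, 60 °C
Reagents that add atoms: none
Why: Pd(II)/pyridine–oxazoline-catalysed asymmetric conjugate addition of an arylboronic acid to a chromone should set C2' under ligand control, the tert-butyl oxazoline selecting the enone face.

Step 4
Reactants: 6 (S)-5,6,7-trimethoxy-2-phenylchroman-4-one
Product: 7 (2S,4S)-5,6,7-trimethoxy-2-phenylchroman-4-ol (2,4-cis)
Conditions: NaBH4, MeOH–THF, 0 °C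
Reagents that add atoms: none
Why: Borohydride reduction with axial hydride delivery to the half-chair flavanone carrying an equatorial 2-phenyl group should give the 2,4-cis alcohol under substrate control.

Step 5
Reactants: 7 (2S,4S)-5,6,7-trimethoxy-2-phenylchroman-4-ol
Product: 8 (2S,4R)-5,6,7-trimethoxy-2-phenylchroman-4-yl benzoate (2,4-trans)
Conditions: PhCO2H, PPh3, DIAD, toluene, −20 °C → rt
Reagents that add atoms: benzoic acid, O=C(O)c1ccccc1
Why: Mitsunobu esterification should invert C4' by SN2 displacement of the oxyphosphonium, and any ionised fraction is also captured axially, so both paths lead to the trans ester.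

Step 6
Reactants: 8 (2S,4R)-5,6,7-trimethoxy-2-phenylchroman-4-yl benzoate
Product: 9 (2S,4R)-5,6,7-trimethoxy-2-phenylchroman-4-ol (2,4-trans)
Conditions: K2CO3, MeOH–THF, rt
Reagents that add atoms: none
Why: Base-catalysed methanolysis cleaves the acyl–oxygen bond, so the C4'–O bond and its configuration are untouched.

Step 7
Reactants: 10 (S)-2-chloro-1-phenylethanol
Product: 11 (S)-tert-butyl(2-chloro-1-phenylethoxy)dimethylsilane
Conditions: TBSCl, imidazole, DMF, rt
Reagents that add atoms: tert-butyldimethylsilyl chloride, CC(C)(C)[Si](C)(C)Cl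
Why: Standard silylation gives an oxygen substituent that is a poor leaving group while it is β to boron in steps 8–10, where an aryloxy group would invite β-elimination.

Step 8
Reactants: 11 (S)-tert-butyl(2-chloro-1-phenylethoxy)dimethylsilane
Product: 12 (R)-tert-butyldimethyl[1-phenyl-2-(4,4,5,5-tetramethyl-1,3,2-dioxaborolan-2-yl)ethoxy]silane
Conditions: B2pin2, CuCl (10 mol %), Xantphos (10 mol %), KOt-Bu, THF, rt
Reagents that add atoms: bis(pinacolato)diboron, CC1(C)OB(OC1(C)C)B1OC(C)(C)C(C)(C)O1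
Why: Copper(I)-catalysed boryl substitution of a primary alkyl chloride replaces Cl by Bpin without touching the carbinol centre (the descriptor changes only through CIP priorities).

Step 9
Reactants: 12 (R)-tert-butyldimethyl[1-phenyl-2-(4,4,5,5-tetramethyl-1,3,2-dioxaborolan-2-yl)ethoxy]silane
Product: 14 (4S,5S)-2-[(2R)-2-(tert-butyldimethylsilyloxy)-2-phenylethyl]-4,5-dicyclohexyl-1,3,2-dioxaborolane, via boronic acid 13 (not isolated)
Conditions: NaIO4, NH4OAc, acetone–H2O, rt; then (S,S)-DICHED, MgSO4, Et2O, rt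
Reagents that add atoms: (1S,2S)-1,2-dicyclohexylethane-1,2-diol, O[C@@H](C1CCCCC1)[C@@H](O)C1CCCCC1
Why: Periodate cleavage of the released pinacol drives hydrolysis to the boronic acid, which is esterified with the C2-symmetric diol that will act as chiral director.

Step 10
Reactants: 14 (4S,5S)-2-[(2R)-2-(tert-butyldimethylsilyloxy)-2-phenylethyl]-4,5-dicyclohexyl-1,3,2-dioxaborolane
Product: 16 (4S,5S)-2-[(1R,3R)-3-(tert-butyldimethylsilyloxy)-1-chloro-3-phenylpropyl]-4,5-dicyclohexyl-1,3,2-dioxaborolane, via dichloromethyl borate 15 (not isolated)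
Conditions: CH2Cl2, n-BuLi, THF, −100 °C; then 14; ZnCl2, −100 °C → rt
Reagents that add atoms: dichloromethane, ClCCl
Why: Matteson homologation, in which ZnCl2-promoted 1,2-migration of the alkyl group expels one diastereotopic chloride of the borate, should set the new C–Cl centre as 1R under control of the (S,S)-diol.

Step 11
Reactants: 16 (4S,5S)-2-[(1R,3R)-3-(tert-butyldimethylsilyloxy)-1-chloro-3-phenylpropyl]-4,5-dicyclohexyl-1,3,2-dioxaborolane; 9 (2S,4R)-5,6,7-trimethoxy-2-phenylchroman-4-ol
Product: 17 (4S,5S)-2-[(1S,3R)-3-(tert-butyldimethylsilyloxy)-3-phenyl-1-{[(2S,4R)-5,6,7-trimethoxy-2-phenylchroman-4-yl]oxy}propyl]-4,5-dicyclohexyl-1,3,2-dioxaborolane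
Conditions: NaH, THF, 0 °C; then 16, THF–DMSO, rt
Reagents that add atoms: none
Why: In this Matteson substitution the alkoxide of 9 adds to boron and its B-to-C 1,2-shift displaces chloride with inversion (1R to 1S), while the C4'–O bond of unit B is never broken and keeps its trans configuration.

Step 12
Reactants: 17 (4S,5S)-2-[(1S,3R)-3-(tert-butyldimethylsilyloxy)-3-phenyl-1-{[(2S,4R)-5,6,7-trimethoxy-2-phenylchroman-4-yl]oxy}propyl]-4,5-dicyclohexyl-1,3,2-dioxaborolane
Product: 18 (4S,5S)-2-[(1S,3R)-3-hydroxy-3-phenyl-1-{[(2S,4R)-5,6,7-trimethoxy-2-phenylchroman-4-yl]oxy}propyl]-4,5-dicyclohexyl-1,3,2-dioxaborolane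
Conditions: TBAF, AcOH, THF, 0 °C → rt
Reagents that add atoms: none
Why: Buffered fluoride desilylation frees the benzylic alcohol without generating a free alkoxide that could attack the robust diol boronic ester.

Step 13
Reactants: 19 3-hydroxy-4,5-dimethoxybenzaldehyde
Product: 20 2-bromo-3-hydroxy-4,5-dimethoxybenzaldehyde
Conditions: Br2, NaOAc, AcOH, rt
Reagents that add atoms: bromine, BrBr
Why: Electrophilic bromination should go to C2, which is ortho to the free phenol and para to the 5-methoxy group, as in the bromination of isovanillin to its 2-bromo derivative.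

Step 14
Reactants: 20 2-bromo-3-hydroxy-4,5-dimethoxybenzaldehyde
Product: 21 2-bromo-4,5-dimethoxy-3-(pivaloyloxy)benzaldehyde
Conditions: PivCl, Et3N, DMAP (cat.), CH2Cl2, 0 °C → rt
Reagents that add atoms: pivaloyl chloride, CC(C)(C)C(=O)Cl
Why: DMAP-catalysed acylation gives a hindered aryl ester that, unlike an aryl silyl ether, is inert to the bifluoride of step 17 and can later be removed without acid or heat.

Step 15
Reactants: 21 2-bromo-4,5-dimethoxy-3-(pivaloyloxy)benzaldehyde
Product: 23 2-bromo-3-hydroxy-5,6-dimethoxyphenyl pivalate, via aryl formate 22 (not isolated)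
Conditions: mCPBA, CH2Cl2, 0 °C → rt; then Et3N, MeOH, 0 °C
Reagents that add atoms: 3-chloroperbenzoic acid, O=C(OO)c1cccc(Cl)c1
Why: Baeyer–Villiger (Dakin-type) oxidation with migration of the aryl group, activated by the para-methoxy substituent, gives the formate, which is methanolysed selectively beside the hindered pivalate.

Step 16
Reactants: 18 (4S,5S)-2-[(1S,3R)-3-hydroxy-3-phenyl-1-{[(2S,4R)-5,6,7-trimethoxy-2-phenylchroman-4-yl]oxy}propyl]-4,5-dicyclohexyl-1,3,2-dioxaborolane; 23 2-bromo-3-hydroxy-5,6-dimethoxyphenyl pivalate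
Product: 24 (4S,5S)-2-[(1S,3S)-3-[2-bromo-4,5-dimethoxy-3-(pivaloyloxy)phenoxy]-3-phenyl-1-{[(2S,4R)-5,6,7-trimethoxy-2-phenylchroman-4-yl]oxy}propyl]-4,5-dicyclohexyl-1,3,2-dioxaborolane
Conditions: PPh3, DIAD, THF, 0 °C → rt
Reagents that add atoms: none
Why: Mitsunobu etherification of the secondary benzylic alcohol by the acidic ortho-bromophenol should invert C3 (the future C2, R to S), and the aryloxy group enters γ to boron, where β-elimination is no longer possible.

Step 17
Reactants: 24 (4S,5S)-2-[(1S,3S)-3-[2-bromo-4,5-dimethoxy-3-(pivaloyloxy)phenoxy]-3-phenyl-1-{[(2S,4R)-5,6,7-trimethoxy-2-phenylchroman-4-yl]oxy}propyl]-4,5-dicyclohexyl-1,3,2-dioxaborolane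
Product: 25 potassium trifluoro{(1S,3S)-3-[2-bromo-4,5-dimethoxy-3-(pivaloyloxy)phenoxy]-3-phenyl-1-{[(2S,4R)-5,6,7-trimethoxy-2-phenylchroman-4-yl]oxy}propyl}borate
Conditions: KHF2 (aq), MeCN, 0 °C → rt; diol removed by Et2O extraction
Reagents that add atoms: potassium hydrogen difluoride, [K+].F[H-]F
Why: Bifluoride exchange at boron converts the diol ester into the trifluoroborate without touching the C–B stereocentre, and the aryl pivalate is stable to these conditions.

Step 18
Reactants: 25 potassium trifluoro{(1S,3S)-3-[2-bromo-4,5-dimethoxy-3-(pivaloyloxy)phenoxy]-3-phenyl-1-{[(2S,4R)-5,6,7-trimethoxy-2-phenylchroman-4-yl]oxy}propyl}borate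
Product: 26 (2S,4R)-6,7-dimethoxy-2-phenyl-4-{[(2S,4R)-5,6,7-trimethoxy-2-phenylchroman-4-yl]oxy}chroman-5-yl pivalate (5-O-pivaloyl beilschmieflavonoid B)
Conditions: cataCXium A Pd G3 (10 mol %), Cs2CO3 (3 equiv), CPME–H2O (10:1), 90 °C, degassed
Reagents that add atoms: none
Why: Proposed new method: Pd(0) inserts into the C4a–Br bond, the trifluoroborate is slowly hydrolysed to the boronic acid, and the α-alkoxyalkyl group passes to palladium through a closed, oxygen-bridged transition state with retention at C4, after which C–C reductive elimination forms C4–C4a. The closest known reaction type is the stereoretentive Suzuki–Miyaura coupling of secondary potassium 1-(benzyloxy)alkyltrifluoroborates with aryl halides; it is run here intramolecularly, and the flavan-4-yl ether, itself an α-substituted benzyl ether, can offer the arene–palladium contact held to stabilise the diorganopalladium intermediate. The unit-A pyran ring closes as a six-membered ring by reductive elimination from a seven-membered oxapalladacycle (formally 6-exo attack of C4 on the aryl carbon held by the O1–C2–C3 tether). No stereocentre is created: the C4 configuration set in steps 10 and 11 is transferred with retention and C2 is untouched. The step needs reductive elimination to outrun β-hydride elimination towards C3 and protodeboronation, which the short tether, the bulky electron-rich di(1-adamantyl)butylphosphine and the ether/arene coordination should favour. The arylation site is fixed by the bromide between O1 and the pivalate-bearing C5, and the pivalate is kept on so that no ortho-phenoxide can expel the C4 ether.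

Step 19
Reactants: 26 (2S,4R)-6,7-dimethoxy-2-phenyl-4-{[(2S,4R)-5,6,7-trimethoxy-2-phenylchroman-4-yl]oxy}chroman-5-yl pivalate
Product: 27 beilschmieflavonoid B, (2S,4R)-6,7-dimethoxy-2-phenyl-4-{[(2S,4R)-5,6,7-trimethoxy-2-phenylchroman-4-yl]oxy}chroman-5-ol
Conditions: DIBAL-H, CH2Cl2, −78 °C; Rochelle salt work-up
Reagents that add atoms: none
Why: Reductive cleavage of the aryl pivalate at low temperature frees the 5-OH without acid, heat or a long-lived phenoxide, so the doubly benzylic C4 ether should survive.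

**Compound list**
1 | 3,4,5-trimethoxyphenol | COc1cc(O)cc(OC)c1OC | starting material
2 | 1-(6-hydroxy-2,3,4-trimethoxyphenyl)ethan-1-one | CC(=O)c1c(O)cc(OC)c(OC)c1OC | intermediate
3 | (E)-3-(dimethylamino)-1-(6-hydroxy-2,3,4-trimethoxyphenyl)prop-2-en-1-one | CN(C)/C=C/C(=O)c1c(O)cc(OC)c(OC)c1OC | intermediate
4 | 5,6,7-trimethoxy-4H-chromen-4-one | COc1cc2occc(=O)c2c(OC)c1OC | intermediate
5 | phenylboronic acid | OB(O)c1ccccc1 | starting material
6 | (S)-5,6,7-trimethoxy-2-phenylchroman-4-one | O=C1C[C@@H](c2ccccc2)Oc2cc(OC)c(OC)c(OC)c21 | intermediate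
7 | (2S,4S)-5,6,7-trimethoxy-2-phenylchroman-4-ol | O[C@H]1C[C@@H](c2ccccc2)Oc2cc(OC)c(OC)c(OC)c21 | intermediate
8 | (2S,4R)-5,6,7-trimethoxy-2-phenylchroman-4-yl benzoate | O=C(O[C@@H]1C[C@@H](c2ccccc2)Oc2cc(OC)c(OC)c(OC)c21)c1ccccc1 | intermediate
9 | (2S,4R)-5,6,7-trimethoxy-2-phenylchroman-4-ol | O[C@@H]1C[C@@H](c2ccccc2)Oc2cc(OC)c(OC)c(OC)c21 | intermediate
10 | (S)-2-chloro-1-phenylethanol | O[C@H](CCl)c1ccccc1 | starting material
11 | (S)-tert-butyl(2-chloro-1-phenylethoxy)dimethylsilane | CC(C)(C)[Si](C)(C)O[C@H](CCl)c1ccccc1 | intermediate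
12 | (R)-tert-butyldimethyl[1-phenyl-2-(4,4,5,5-tetramethyl-1,3,2-dioxaborolan-2-yl)ethoxy]silane | CC(C)(C)[Si](C)(C)O[C@H](CB1OC(C)(C)C(C)(C)O1)c1ccccc1 | intermediate
13 | (R)-[2-(tert-butyldimethylsilyloxy)-2-phenylethyl]boronic acid | CC(C)(C)[Si](C)(C)O[C@H](CB(O)O)c1ccccc1 | intermediate
14 | (4S,5S)-2-[(2R)-2-(tert-butyldimethylsilyloxy)-2-phenylethyl]-4,5-dicyclohexyl-1,3,2-dioxaborolane | CC(C)(C)[Si](C)(C)O[C@H](CB1O[C@@H](C2CCCCC2)[C@H](C2CCCCC2)O1)c1ccccc1 | intermediate
15 | lithium (4S,5S)-2-[(2R)-2-(tert-butyldimethylsilyloxy)-2-phenylethyl]-4,5-dicyclohexyl-2-(dichloromethyl)-1,3,2-dioxaborolan-2-uide | [Li+].CC(C)(C)[Si](C)(C)O[C@H](C[B-]1(C(Cl)Cl)O[C@@H](C2CCCCC2)[C@H](C2CCCCC2)O1)c1ccccc1 | intermediate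
16 | (4S,5S)-2-[(1R,3R)-3-(tert-butyldimethylsilyloxy)-1-chloro-3-phenylpropyl]-4,5-dicyclohexyl-1,3,2-dioxaborolane | CC(C)(C)[Si](C)(C)O[C@@H](c1ccccc1)C[C@H](Cl)B1O[C@@H](C2CCCCC2)[C@H](C2CCCCC2)O1 | intermediate
17 | (4S,5S)-2-[(1S,3R)-3-(tert-butyldimethylsilyloxy)-3-phenyl-1-{[(2S,4R)-5,6,7-trimethoxy-2-phenylchroman-4-yl]oxy}propyl]-4,5-dicyclohexyl-1,3,2-dioxaborolane | CC(C)(C)[Si](C)(C)O[C@@H](c1ccccc1)C[C@@H](O[C@@H]1C[C@@H](c2ccccc2)Oc2cc(OC)c(OC)c(OC)c21)B1O[C@@H](C2CCCCC2)[C@H](C2CCCCC2)O1 | intermediate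
18 | (4S,5S)-2-[(1S,3R)-3-hydroxy-3-phenyl-1-{[(2S,4R)-5,6,7-trimethoxy-2-phenylchroman-4-yl]oxy}propyl]-4,5-dicyclohexyl-1,3,2-dioxaborolane | O[C@@H](c1ccccc1)C[C@@H](O[C@@H]1C[C@@H](c2ccccc2)Oc2cc(OC)c(OC)c(OC)c21)B1O[C@@H](C2CCCCC2)[C@H](C2CCCCC2)O1 | intermediate
19 | 3-hydroxy-4,5-dimethoxybenzaldehyde | COc1cc(C=O)cc(O)c1OC | starting material
20 | 2-bromo-3-hydroxy-4,5-dimethoxybenzaldehyde | COc1cc(C=O)c(Br)c(O)c1OC | intermediate
21 | 2-bromo-4,5-dimethoxy-3-(pivaloyloxy)benzaldehyde | COc1cc(C=O)c(Br)c(OC(=O)C(C)(C)C)c1OC | intermediate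
22 | 2-bromo-3-(formyloxy)-5,6-dimethoxyphenyl pivalate | COc1cc(OC=O)c(Br)c(OC(=O)C(C)(C)C)c1OC | intermediate
23 | 2-bromo-3-hydroxy-5,6-dimethoxyphenyl pivalate | COc1cc(O)c(Br)c(OC(=O)C(C)(C)C)c1OC | intermediate
24 | (4S,5S)-2-[(1S,3S)-3-[2-bromo-4,5-dimethoxy-3-(pivaloyloxy)phenoxy]-3-phenyl-1-{[(2S,4R)-5,6,7-trimethoxy-2-phenylchroman-4-yl]oxy}propyl]-4,5-dicyclohexyl-1,3,2-dioxaborolane | COc1cc(O[C@H](c2ccccc2)C[C@@H](O[C@@H]2C[C@@H](c3ccccc3)Oc3cc(OC)c(OC)c(OC)c32)B2O[C@@H](C3CCCCC3)[C@H](C3CCCCC3)O2)c(Br)c(OC(=O)C(C)(C)C)c1OC | intermediate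
25 | potassium trifluoro{(1S,3S)-3-[2-bromo-4,5-dimethoxy-3-(pivaloyloxy)phenoxy]-3-phenyl-1-{[(2S,4R)-5,6,7-trimethoxy-2-phenylchroman-4-yl]oxy}propyl}borate | [K+].F[B-](F)(F)[C@H](O[C@@H]1C[C@@H](c2ccccc2)Oc2cc(OC)c(OC)c(OC)c21)C[C@@H](c1ccccc1)Oc1cc(OC)c(OC)c(OC(=O)C(C)(C)C)c1Br | intermediate
26 | (2S,4R)-6,7-dimethoxy-2-phenyl-4-{[(2S,4R)-5,6,7-trimethoxy-2-phenylchroman-4-yl]oxy}chroman-5-yl pivalate | COc1cc2c(c(OC(=O)C(C)(C)C)c1OC)[C@H](O[C@@H]1C[C@@H](c3ccccc3)Oc3cc(OC)c(OC)c(OC)c31)C[C@@H](c1ccccc1)O2 | intermediate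
27 | beilschmieflavonoid B | COc1cc2c(c(O)c1OC)[C@H](O[C@@H]1C[C@@H](c3ccccc3)Oc3cc(OC)c(OC)c(OC)c31)C[C@@H](c1ccccc1)O2 | target

**Count and risks**
Total: 19 steps. Longest linear sequence: 12 steps (from 1 through steps 1–6, 11, 12, 16–19).

Step 18 (proposed new method). The secondary alkylpalladium may undergo β-hydride elimination towards C3 or the α-alkoxy boron species may protodeboronate before transmetalation. Oxidative addition into the di-ortho-oxygenated bromide may be slow, and partial pivalate hydrolysis could open an ortho-quinone methide pathway that erodes C4. The fallback uses known chemistry, sets out from flavanone 6 and returns at target 27. BCl3 (CH2Cl2, −78 → 0 °C) removes the carbonyl-chelated 5-O-methyl group to give (S)-5-hydroxy-6,7-dimethoxy-2-phenylchroman-4-one F1. NaBH4 then gives (2S,4S)-6,7-dimethoxy-2-phenylchromane-4,5-diol F2. Warming F2 with alcohol 9 (toluene, 4 Å sieves, about 80 °C) should generate the ortho-quinone methide across C5–C4a–C4 by loss of water, and oxa-Michael addition of 9 would give 27. The trans relationship at C4 would come from axial approach and from the preference of a C4 substituent next to the C5 oxygen for the pseudo-axial position.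

Step 11. Attack of the hindered, pseudo-axial secondary alkoxide on boron may be slow, so that dehydrochlorination of the α-chloro boronic ester or attack at the diol ester competes with the 1,2-shift. The fallback sets out from chloride 16 and returns at 17. Lithium benzyl oxide (BnOH, n-BuLi, THF), the standard small nucleophile for this substitution, would give (4S,5S)-2-[(1S,3R)-1-(benzyloxy)-3-(tert-butyldimethylsilyloxy)-3-phenylpropyl]-4,5-dicyclohexyl-1,3,2-dioxaborolane F3. Hydrogenolysis (H2, Pd/C, EtOAc) would give the α-hydroxy boronic ester (4S,5S)-2-[(1S,3R)-3-(tert-butyldimethylsilyloxy)-1-hydroxy-3-phenylpropyl]-4,5-dicyclohexyl-1,3,2-dioxaborolane F4. The cis alcohol 7 would be converted with Cl3CCN and DBU into (2S,4S)-5,6,7-trimethoxy-2-phenylchroman-4-yl 2,2,2-trichloroacetimidate F5. TMSOTf-catalysed coupling of F4 with F5 at −78 °C would then form the C4'–O bond by axial capture of the flavan-4-yl cation (2,4-trans) and give 17. Control at C4' thus changes from stereospecific relay to stereoelectronic control.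

Step 5. The electron-rich, peri-substituted benzylic oxyphosphonium may ionise, leading to elimination to the flav-3-ene or to partial retention instead of clean inversion. The fallback sets out from 7 and returns at 9, bypassing 8. SOCl2 (Et2O, 0 °C) would give (2S,4R)-4-chloro-5,6,7-trimethoxy-2-phenylchromane F6, used crude. Silver carbonate in aqueous acetone would hydrolyse it by an SN1 path in which water attacks the cation axially, giving the trans alcohol 9.

**Further compounds**
F1 | step 18 | (S)-5-hydroxy-6,7-dimethoxy-2-phenylchroman-4-one | O=C1C[C@@H](c2ccccc2)Oc2cc(OC)c(OC)c(O)c21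
F2 | step 18 | (2S,4S)-6,7-dimethoxy-2-phenylchromane-4,5-diol | O[C@H]1C[C@@H](c2ccccc2)Oc2cc(OC)c(OC)c(O)c21
F3 | step 11 | (4S,5S)-2-[(1S,3R)-1-(benzyloxy)-3-(tert-butyldimethylsilyloxy)-3-phenylpropyl]-4,5-dicyclohexyl-1,3,2-dioxaborolane | CC(C)(C)[Si](C)(C)O[C@@H](c1ccccc1)C[C@@H](OCc1ccccc1)B1O[C@@H](C2CCCCC2)[C@H](C2CCCCC2)O1
F4 | step 11 | (4S,5S)-2-[(1S,3R)-3-(tert-butyldimethylsilyloxy)-1-hydroxy-3-phenylpropyl]-4,5-dicyclohexyl-1,3,2-dioxaborolane | CC(C)(C)[Si](C)(C)O[C@@H](c1ccccc1)C[C@@H](O)B1O[C@@H](C2CCCCC2)[C@H](C2CCCCC2)O1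
F5 | step 11 | (2S,4S)-5,6,7-trimethoxy-2-phenylchroman-4-yl 2,2,2-trichloroacetimidate | N=C(O[C@H]1C[C@@H](c2ccccc2)Oc2cc(OC)c(OC)c(OC)c21)C(Cl)(Cl)Cl
F6 | step 5 | (2S,4R)-4-chloro-5,6,7-trimethoxy-2-phenylchromane | Cl[C@@H]1C[C@@H](c2ccccc2)Oc2cc(OC)c(OC)c(OC)c21
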